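**Retrosynthetic overview**

- Phyltetralin ⇒ (two O-methylations) the 2,3-bis(hydroxymethyl)tetralin ⇒ (reduction of all ester groups) a 1-aryltetralin-2,3-dicarboxylate carrying two (R)-lactate ester auxiliaries.
- Feature used: ring B (C1–C2–C3–C4–C4a–C8a, fused to the dimethoxybenzo ring A at C4a–C8a) carries on C2 and C3 two trans one-carbon arms (C2a, C3a) that can both be traced back to carboxyl carbons, so a fumarate unit lies between C1 and C4.
- Key disconnection: C1–C2 and C3–C4, a Diels–Alder reaction between the (E)-α-aryl o-quinodimethane of ring A (exocyclic C8a=C1 and C4a=C4) and a fumarate of ethyl (R)-lactate. Ring B is the only ring formed; ring A and the pendant aryl ring are bought.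
- The diene comes from a bis-benzylic 1,4-dibromide by zinc-induced 1,4-elimination, the dibromide from the diol made by adding lithiated 2-bromo-4,5-dimethoxybenzyl alcohol to veratraldehyde; the dienophile comes from fumaryl chloride and ethyl (R)-lactate.

Key step: step 4

Assumption: the unchelated bis-(R)-lactate fumarate is taken to react on its Si,Si face, which leads to (2S,3S); if the sense proved opposite, the same route would be run with the fumarate of ethyl (S)-lactate.

**Route**

Step 1
Reactants: 1 fumaryl chloride; 2 ethyl (R)-lactate (2.1 equiv)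
Product: 3 bis[(2R)-1-ethoxy-1-oxopropan-2-yl] (2E)-but-2-enedioate
Conditions: pyridine (2.2 equiv), DMAP (cat.), CH2Cl2, 0 °C → rt
Reagents that add atoms: none
Why: Double O-acylation of the secondary alcohol by the acid chloride (nucleophilic acyl substitution, pyridine as HCl acceptor) should leave the lactate stereocentres and the E double bond untouched.

Step 2
Reactants: 4 2-bromo-4,5-dimethoxybenzyl alcohol; 5 veratraldehyde
Product: 7 [2-(hydroxymethyl)-4,5-dimethoxyphenyl](3,4-dimethoxyphenyl)methanol (racemic), via aryllithium alkoxide 6 (not isolated)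
Conditions: n-BuLi (2.1 equiv), THF, −78 °C; then 5, −78 → 0 °C; H2O quench
Reagents that add atoms: none
Why: The first equivalent of n-BuLi deprotonates the hydroxyl and the second performs bromine–lithium exchange; 1,2-addition of the aryllithium to the non-enolisable aldehyde should give the benzhydrol, whose new stereocentre is racemic and is erased in step 4.

Step 3
Reactants: 7 [2-(hydroxymethyl)-4,5-dimethoxyphenyl](3,4-dimethoxyphenyl)methanol
Product: 8 1-[bromo(3,4-dimethoxyphenyl)methyl]-2-(bromomethyl)-4,5-dimethoxybenzene (racemic)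
Conditions: PBr3 (0.8 equiv), CH2Cl2, −10 → 0 °C; non-aqueous work-up (filtration through dry K2CO3), cold concentration, used at once
Reagents that add atoms: phosphorus tribromide, BrP(Br)Br
Why: Deoxybromination with PBr3: both hydroxyls should be O-phosphitylated before either C–O bond ionises, which holds back ring closure to the cyclic ether, and bromide then displaces at the primary benzylic carbon (SN2) and at the benzhydryl carbon (SN1 through the doubly stabilised cation).

Step 4
Reactants: 8 1-[bromo(3,4-dimethoxyphenyl)methyl]-2-(bromomethyl)-4,5-dimethoxybenzene; 3 bis[(2R)-1-ethoxy-1-oxopropan-2-yl] (2E)-but-2-enedioate (1.5 equiv)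
Product: 10 bis[(2R)-1-ethoxy-1-oxopropan-2-yl] (1R,2S,3S)-1-(3,4-dimethoxyphenyl)-6,7-dimethoxy-1,2,3,4-tetrahydronaphthalene-2,3-dicarboxylate, via (E)-α-aryl o-quinodimethane 9 (not isolated)
Conditions: activated Zn dust (3 equiv), 1,4-dioxane, ultrasound, 20–25 °C, 8 added slowly to Zn and 3
Reagents that add atoms: none
Why: Zinc inserts into a benzylic C–Br bond of 8 and the benzylic zinc species expels the second bromide in a 1,4-elimination, giving diene 9 with the aryl group outward (E) because the inward position is blocked by the neighbouring exocyclic methylene; the closest known reaction type is the zinc-induced debromination of α,α′-dibromo-o-xylenes with in situ Diels–Alder trapping, combined with the auxiliary-controlled cycloadditions of lactate fumarates. Ring B (C1–C2–C3–C4–C4a–C8a) closes by an intermolecular suprafacial [4+2] cycloaddition that forms C1–C2 and C3–C4 together and is driven by rearomatisation of ring A. The 2,3-trans relation is copied from the E geometry of the fumarate. The absolute configuration at C2 and C3 is set by the (R)-lactate units: the diene should add to the Si,Si face and give (2S,3S). C1 is set by the E geometry of the diene together with exo placement of the C2 ester (the C3 ester sits endo), which keeps that ester away from the twisted aryl group and should give the 1,2-trans, (1R) adduct. The step needs face selectivity (auxiliary, room-temperature generation, dioxane as donor for Zn(II) so that the dienophile reacts unchelated), exo selectivity at C2 (aryl/ester repulsion) and preference over diene dimerisation (slow addition of 8 into excess 3); 10 is to be purified to one diastereomer before the auxiliaries are removed.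

Step 5
Reactants: 10 bis[(2R)-1-ethoxy-1-oxopropan-2-yl] (1R,2S,3S)-1-(3,4-dimethoxyphenyl)-6,7-dimethoxy-1,2,3,4-tetrahydronaphthalene-2,3-dicarboxylate
Product: 11 [(1R,2S,3S)-1-(3,4-dimethoxyphenyl)-6,7-dimethoxy-1,2,3,4-tetrahydronaphthalene-2,3-diyl]dimethanol
Conditions: LiAlH4 (excess), THF, 0 °C → reflux; aqueous NaOH work-up
Reagents that add atoms: none
Why: LiAlH4 reduction of all four ester groups turns the ring carboxyl carbons into the C2a and C3a primary alcohols and releases the auxiliary as water-soluble (R)-propane-1,2-diol and ethanol; C1–C3 are not involved and the all-equatorial trans,trans arrangement has no tendency to epimerise.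

Step 6
Reactants: 11 [(1R,2S,3S)-1-(3,4-dimethoxyphenyl)-6,7-dimethoxy-1,2,3,4-tetrahydronaphthalene-2,3-diyl]dimethanol
Product: 12 phyltetralin, (1R,2S,3S)-1-(3,4-dimethoxyphenyl)-6,7-dimethoxy-2,3-bis(methoxymethyl)-1,2,3,4-tetrahydronaphthalene
Conditions: NaH (3 equiv), MeI (excess), THF–DMF, 0 °C → rt
Reagents that add atoms: iodomethane, CI
Why: Williamson etherification of the two primary alkoxides with iodomethane should give the bis(methyl ether) with no stereocentre involved.

**Compound list**

1 | fumaryl chloride | O=C(Cl)/C=C/C(=O)Cl | starting material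
2 | ethyl (R)-lactate | C[C@@H](O)C(=O)OCC | starting material
3 | bis[(2R)-1-ethoxy-1-oxopropan-2-yl] (2E)-but-2-enedioate | CCOC(=O)[C@@H](C)OC(=O)/C=C/C(=O)O[C@H](C)C(=O)OCC | intermediate
4 | 2-bromo-4,5-dimethoxybenzyl alcohol | COc1cc(Br)c(CO)cc1OC | starting material
5 | veratraldehyde (3,4-dimethoxybenzaldehyde) | COc1ccc(C=O)cc1OC | starting material
6 | lithium (2-lithio-4,5-dimethoxyphenyl)methoxide, formed in situ | [Li]OCc1cc(OC)c(OC)cc1[Li] | intermediate
7 | [2-(hydroxymethyl)-4,5-dimethoxyphenyl](3,4-dimethoxyphenyl)methanol, racemic | COc1ccc(C(O)c2cc(OC)c(OC)cc2CO)cc1OC | intermediate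
8 | 1-[bromo(3,4-dimethoxyphenyl)methyl]-2-(bromomethyl)-4,5-dimethoxybenzene, racemic | COc1cc(CBr)c(C(Br)c2ccc(OC)c(OC)c2)cc1OC | intermediate
9 | (6E)-6-[(3,4-dimethoxyphenyl)methylidene]-2,3-dimethoxy-5-methylidenecyclohexa-1,3-diene, formed in situ | C=C1C=C(OC)C(OC)=C/C1=C\c1ccc(OC)c(OC)c1 | intermediate
10 | bis[(2R)-1-ethoxy-1-oxopropan-2-yl] (1R,2S,3S)-1-(3,4-dimethoxyphenyl)-6,7-dimethoxy-1,2,3,4-tetrahydronaphthalene-2,3-dicarboxylate | CCOC(=O)[C@@H](C)OC(=O)[C@H]1Cc2cc(OC)c(OC)cc2[C@@H](c2ccc(OC)c(OC)c2)[C@@H]1C(=O)O[C@H](C)C(=O)OCC | intermediate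
11 | [(1R,2S,3S)-1-(3,4-dimethoxyphenyl)-6,7-dimethoxy-1,2,3,4-tetrahydronaphthalene-2,3-diyl]dimethanol | OC[C@H]1Cc2cc(OC)c(OC)cc2[C@@H](c2ccc(OC)c(OC)c2)[C@@H]1CO | intermediate
12 | phyltetralin, (1R,2S,3S)-1-(3,4-dimethoxyphenyl)-6,7-dimethoxy-2,3-bis(methoxymethyl)-1,2,3,4-tetrahydronaphthalene | COC[C@H]1Cc2cc(OC)c(OC)cc2[C@@H](c2ccc(OC)c(OC)c2)[C@@H]1COC | target

**Step count and risks**

Total step count: 6. Longest linear sequence: 5 steps (steps 2, 3, 4, 5, 6); step 1 is the convergent branch.

Steps most likely to fail:

1. Step 4. The lactate units may discriminate the two fumarate faces too weakly, or Zn(II) may change the reacting conformer of the dienophile, so that the adduct cannot be brought to one diastereomer. The fallback sets out from 8 and comes back at 11. The same zinc-induced generation of diene 9 is run with commercial dimethyl fumarate, which should give racemic dimethyl (1R*,2S*,3S*)-1-(3,4-dimethoxyphenyl)-6,7-dimethoxy-1,2,3,4-tetrahydronaphthalene-2,3-dicarboxylate F1. Reduction with LiAlH4 in THF should give racemic [(1R*,2S*,3S*)-1-(3,4-dimethoxyphenyl)-6,7-dimethoxy-1,2,3,4-tetrahydronaphthalene-2,3-diyl]dimethanol F2. Its enantiomers would be separated by preparative chromatography on a polysaccharide chiral stationary phase, the (1R,2S,3S) enantiomer being 11. Stereocontrol is thereby moved from the auxiliary to a resolution.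

2. Step 3. The benzhydryl cation may be captured by the neighbouring hydroxymethyl group before that group is activated, closing the cyclic ether instead of giving the dibromide. The fallback sets out from 7 and comes back at 8. Diol 7 is cyclised on purpose (p-TsOH cat., CH2Cl2) to the stable, purifiable 1-(3,4-dimethoxyphenyl)-5,6-dimethoxy-1,3-dihydroisobenzofuran F3. This ether is then cleaved with anhydrous HBr (HBr in AcOH/CH2Cl2, 0 °C): the benzhydryl C–O bond should open by SN1, and the electron-rich primary benzylic alcohol so released should be converted into the bromide by the excess HBr, giving 8 for immediate use.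

3. Step 2. The lithium alkoxide may aggregate and precipitate at −78 °C, leaving bromine–lithium exchange incomplete and the addition sluggish. The fallback sets out from 4 and comes back at 7. Alcohol 4 is silylated (TIPSCl, imidazole, DMF) to [(2-bromo-4,5-dimethoxybenzyl)oxy]tri(propan-2-yl)silane F4. Exchange with one equivalent of n-BuLi (THF, −78 °C) gives a soluble monolithium reagent, and its addition to 5 should give (3,4-dimethoxyphenyl)[4,5-dimethoxy-2-({[tri(propan-2-yl)silyl]oxy}methyl)phenyl]methanol F5. TBAF in THF then removes the silyl group under non-acidic conditions to give 7. The bulky silyl group is chosen to resist 1,4 O→C silyl migration in the aryllithium.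

**Further compounds**

F1 | step 4 | racemic dimethyl (1R*,2S*,3S*)-1-(3,4-dimethoxyphenyl)-6,7-dimethoxy-1,2,3,4-tetrahydronaphthalene-2,3-dicarboxylate (both enantiomers written) | COC(=O)[C@H]1Cc2cc(OC)c(OC)cc2[C@@H](c2ccc(OC)c(OC)c2)[C@@H]1C(=O)OC.COC(=O)[C@@H]1Cc2cc(OC)c(OC)cc2[C@H](c2ccc(OC)c(OC)c2)[C@H]1C(=O)OC
F2 | step 4 | racemic [(1R*,2S*,3S*)-1-(3,4-dimethoxyphenyl)-6,7-dimethoxy-1,2,3,4-tetrahydronaphthalene-2,3-diyl]dimethanol (both enantiomers written) | OC[C@H]1Cc2cc(OC)c(OC)cc2[C@@H](c2ccc(OC)c(OC)c2)[C@@H]1CO.OC[C@@H]1Cc2cc(OC)c(OC)cc2[C@H](c2ccc(OC)c(OC)c2)[C@H]1CO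
F3 | step 3 | 1-(3,4-dimethoxyphenyl)-5,6-dimethoxy-1,3-dihydroisobenzofuran (racemic) | COc1ccc(C2OCc3cc(OC)c(OC)cc32)cc1OC
F4 | step 2 | [(2-bromo-4,5-dimethoxybenzyl)oxy]tri(propan-2-yl)silane | COc1cc(Br)c(CO[Si](C(C)C)(C(C)C)C(C)C)cc1OC
F5 | step 2 | (3,4-dimethoxyphenyl)[4,5-dimethoxy-2-({[tri(propan-2-yl)silyl]oxy}methyl)phenyl]methanol (racemic) | COc1ccc(C(O)c2cc(OC)c(OC)cc2CO[Si](C(C)C)(C(C)C)C(C)C)cc1OC
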